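**Retrosynthetic overview**
1. Both stereocentres (2R,3S) and the A, C and B rings are bought as (+)-catechin (1). No ring of the target is built. The only ring formed is a temporary 1,3-benzodioxole, made first from Ph2CCl2 (2) to give ketal 3 and removed last.
2. The key disconnection is the C7–O–C(=O) aryl ester bond. It leads back to triol 3 and 3,4,5-tris(benzyloxy)benzaldehyde (4), joined at an anode with the achiral carbene precursor 5 to give 6.
3. The final disconnection is three O-benzyl groups plus the ketal, all removed in one hydrogenolysis (6 → target 7).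
4. The ketal costs one step. It blocks catechol oxidation, catechol acylation and base-induced C2 epimerisation through a B-ring quinone methide.

Assumption: 4 and 5 are treated as catalogue chemicals.

**Step 1**
Reactants: 1, (+)-catechin; 2, dichlorodiphenylmethane
Product: 3, 3',4'-O-diphenylmethylene-(+)-catechin = (2R,3S)-2-(2,2-diphenyl-1,3-benzodioxol-5-yl)chromane-3,5,7-triol
Conditions: 2 (1.3 equiv), K2CO3 (3 equiv), MeCN, Ar, rt, 24 h
Reagents that add atoms: dichlorodiphenylmethane, ClC(Cl)(c1ccccc1)c1ccccc1
Why: This is a catechol ketalisation (double O-alkylation via the stabilised chlorodiphenylmethyl cation); only the ortho-dihydroxy B ring can close a five-membered benzodioxole, mono-adducts at the meta-related A-ring phenols or at 3-OH hydrolyse on work-up, and C2/C3 are untouched.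

**Step 2 (key step)**
Reactants: 3, ketal triol (1.3 equiv, excess recovered); 4, 3,4,5-tris(benzyloxy)benzaldehyde (1.0 equiv)
Product: 6, (2R,3S)-2-(2,2-diphenyl-1,3-benzodioxol-5-yl)-3,5-dihydroxychroman-7-yl 3,4,5-tris(benzyloxy)benzoate
Conditions: 5 (2-mesityl-6,7-dihydro-5H-pyrrolo[2,1-c][1,2,4]triazol-2-ium chloride, 20 mol %), DBU (1.5 equiv), Bu4NBF4 (0.1 M), 4 Å MS, MeCN–THF 4:1, Ar, 20 °C; undivided cell, RVC(+)/Pt(–), anode held at ca. –0.2 V vs SCE (set by CV between the Breslow wave and the onset of 3·DBU), 2.1 F/mol of 4
Reagents that add atoms: 3,4,5-tris(benzyloxy)benzaldehyde, O=Cc1cc(OCc2ccccc2)c(OCc2ccccc2)c(OCc2ccccc2)c1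
Why: Proposed new method: site-selective anodic NHC-catalysed dehydrogenative aroylation of an unprotected flavan-3-ol triol, in which the carbene from 5/DBU adds to 4 to give the Breslow enaminol, this loses 2 e–/H+ at the anode several hundred mV before the phenol·DBU pairs of 3 oxidise, and the resulting 2-aroyltriazolium has its carbonyl shielded by the orthogonal N-mesityl ring; the DBU-activated 7-OH (both ortho positions are C–H) attacks faster than the 5-OH (ortho to C4a/C4H2) or the neutral, hindered secondary 3-OH, which releases the carbene while DBU-H+ is reduced to H2 at Pt (net ArCHO + Ar'OH → ArCO2Ar' + H2); because NHCs can re-ionise aryl esters, any 5-O-ester can return to the acyl azolium pool and drain to the less hindered 7-O-ester; no stereocentre is made, and C2 cannot epimerise because the ketal prevents B-ring quinone methide formation; the closest known reaction type is NHC-mediated anodic oxidative esterification of aldehydes with simple alcohols (and chemical-oxidant NHC esterification with simple phenols), not yet shown on an oxidation-labile polyphenol or with phenol/phenol/alcohol site selection.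

**Step 3**
Reactants: 6, protected 7-O-gallate
Product: 7, (2R,3S)-2-(3,4-dihydroxyphenyl)-3,5-dihydroxychroman-7-yl 3,4,5-trihydroxybenzoate
Conditions: H2 (1 atm), 20 % Pd(OH)2/C, THF–EtOAc 1:1, rt; filter under Ar, Sephadex LH-20
Reagents that add atoms: none
Why: Catalytic hydrogenolysis cleaves the three ArO–CH2Ph bonds and both benzhydrylic C–O bonds of the ketal (giving toluene and Ph2CH2) in one operation; the aryl ester is not reduced, the non-nucleophilic solvent avoids alcoholysis of the phenolic ester, and the cyclic C2–O1 ether of flavan-3-ols normally survives these conditions, so (2R,3S) is retained.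

**Compound list**
1 | (+)-catechin, (2R,3S) | Oc1cc(O)c2c(c1)O[C@H](c1ccc(O)c(O)c1)[C@@H](O)C2 | starting material
2 | dichlorodiphenylmethane | ClC(Cl)(c1ccccc1)c1ccccc1 | starting material
3 | 3',4'-O-diphenylmethylene-(+)-catechin | Oc1cc(O)c2c(c1)O[C@H](c1ccc3c(c1)OC(c1ccccc1)(c1ccccc1)O3)[C@@H](O)C2 | intermediate
4 | 3,4,5-tris(benzyloxy)benzaldehyde | O=Cc1cc(OCc2ccccc2)c(OCc2ccccc2)c(OCc2ccccc2)c1 | starting material
5 | 2-mesityl-6,7-dihydro-5H-pyrrolo[2,1-c][1,2,4]triazol-2-ium chloride (achiral precatalyst, transfers no atoms) | Cc1cc(C)c(c(C)c1)[n+]1cn2CCCc2n1.[Cl-] | starting material (catalyst)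
6 | (2R,3S)-2-(2,2-diphenyl-1,3-benzodioxol-5-yl)-3,5-dihydroxychroman-7-yl 3,4,5-tris(benzyloxy)benzoate | O=C(Oc1cc(O)c2c(c1)O[C@H](c1ccc3c(c1)OC(c1ccccc1)(c1ccccc1)O3)[C@@H](O)C2)c1cc(OCc2ccccc2)c(OCc2ccccc2)c(OCc2ccccc2)c1 | intermediate
7 | (2R,3S)-2-(3,4-dihydroxyphenyl)-3,5-dihydroxychroman-7-yl 3,4,5-trihydroxybenzoate | O=C(Oc1cc(O)c2c(c1)O[C@H](c1ccc(O)c(O)c1)[C@@H](O)C2)c1cc(O)c(O)c(O)c1 | target

**Total steps:** 3. **Longest linear sequence:** 3.

**Steps most likely to fail**
1. Step 2 (proposed new step). The risks are insufficient 7-O versus 5-O selectivity, 5,7-diester formation, anodic phenol oxidation, and slow turnover of the carbene in the presence of acidic phenols. Regiochemistry is checked by the downfield shift of both H-6 and H-8 and by a 5-OH/H-4 NOE. Fallback (known chemistry): drop the aldehyde/electrolysis route. Convert commercial 3,4,5-tris(benzyloxy)benzoic acid to its chloride ((COCl)2, cat. DMF). Acylate 3 with 1.0 equiv of it (Et3N, CH2Cl2–THF, –20 °C), then separate the 7-O and 5-O esters by chromatography.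
2. Step 1. The risks are a modest yield and oligomeric A-ring by-products. Fallback: replace the covalent ketal with a transient cyclic 3',4'-phenylboronate (PhB(OH)2, 4 Å MS, MeCN). Carry it directly into the esterification and let it hydrolyse on aqueous work-up, so the last step only removes benzyl groups.
3. Step 3. The risks are sluggish ketal hydrogenolysis, partial ester loss, and air oxidation of 7. Fallback: change the protecting-group set to all-silicon, with a 3',4'-O-di-tert-butylsilylene on catechin and 3,4,5-tris(TBSO)benzaldehyde as the acyl partner. Finish with a non-reductive fluoride deprotection (Et3N·3HF, THF, 0 °C).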